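Two things are asked of these flasks, a row of J at the end and its course:

| flask | Z | E | remark | time |
|---|---|---|---|---|
| west | 0.10 M | 1.2 mol% | run made earlier |  |
| north | 0.10 M | 23 mol% | run made earlier |  |
| gamma | 0.10 M | 1 mol% |  | 20 min |
| delta | 0.10 M | 2 mol% |  | 20 min |
| epsilon | 0.10 M | 4 mol% |  | 20 min |
| theta | 0.10 M | 8 mol% |  | 20 min |
| beta | 0.10 M | 15 mol% |  | 20 min |

- amount of J at the end, in percent of the Z charged for gamma, delta, epsilon, theta, beta, in this order
- the course of these numbers from the first flask to the last (hardly changes / falls, then rises / falls all the way / rises, then falls / rises all the way)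

| run | time / min | J / % | Z / % |
|---|---|---|---|
| west | 2.00 | 12.3 | 58.3 |
| west | 4.00 | 17.4 | 41.5 |
| west | 6.00 | 20.8 | 27.8 |
| west | 8.00 | 23.7 | 23.4 |
| west | 10.0 | 26.3 | 14.6 |
| west | 12.0 | 29.1 | 14.1 |
| west | 15.0 | 28.8 | 9.5 |
| north | 2.00 | 36.3 | 40.0 |
| north | 4.00 | 55.2 | 17.2 |
| north | 6.00 | 61.8 | 7.1 |
| north | 8.00 | 66.5 | 3.1 |
| north | 10.0 | 70.0 | 1.6 |
| north | 12.0 | 73.1 | 0 |
| north | 15.0 | 70.6 | 0 |

(readings scatter by 1 percentage point)

- the numbers in the tables scatter with a standard deviation of 1 percentage point
- "hardly changes" means that all values lie within two and a half points (for a concentration: within two and a half percent of the largest)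

1. West loses 29.4% of its charge without J by 2.00 min, but just 10 percentage points more between 6.00 min and 15.0 min, when Z is low, so this reckoning takes the side loss as second order in Z and the way into chains as first order.

2. Each flask then folds into B, the first-order rate constant into chains over the rate constant of the side loss at full charge, a selectivity factor. With J and Z as fractions of the charge, J = B·ln[(1 + B)/(B + Z)], which gives B·ln(1 + 1/B) once Z is used up.

3. North levels off at 71.2% from 10.0 min on, a reading close to the 69.3% that B = 1 gives, so north is read as B = 1.

4. Scaling by the square root of the loading gives west 0.228, and with its Z at 15.0 min that means 30.5% J against 28.8% read, whereas the first power gives 10.3%. So gamma has 0.209, the partition number, and beta has 0.808.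

5. The one number gives J with Z used up, but each flask is stopped at 20 min, so a clock is needed as well. North's Z at 4.00 min gives a chain rate constant of 0.306 /min, which this reckoning scales with B. That leaves gamma 0.231 as Z/(Z + B), so Z is 6.25% and J is 31.2%, against the 36.7% that this reckoning gives gamma with Z used up. Beta comes to 64.7% against 65.1% on the same reckoning with Z used up. J therefore rises from gamma to beta.

The forecast gave 32%, 41%, 51%, 60% and 67%, and said “J rises all the way”; at beta it stands above this reckoning.

The flasks give 31.2%, 40.2%, 50.0%, 59.8% and 67.1%, a course that rises all the way, with beta 2.4 points above this reckoning.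

    E → 2 X (k = 2.50 × 10⁻⁴ /s)
    Z + X → L + J (k = 2.80 × 10⁵ /M/s)
    Z + L → J + L, rate k3*[L]*[Z] (k = 29000 /M/s)
    2 L → Q (k = 2.00 × 10⁸ /M/s)
    2 Z → G (k = 0.0230 /M/s)

In gamma, the conversion of 2 Z into G uses Z 2.8 times as fast as the conversion of Z into J at 1.82 min, but 0.38 times as fast at 20.0 min, when Z stands at 7.34%. In gamma at that time Z over B, which is the same ratio of the two ways in this reckoning, is 0.351, and in delta, B of 0.295 with the 5.05% of Z left at 20.0 min gives 39.0% J, where delta holds 40.2%.

Readings and results stem from a simulated flask for an exercise; noise was put on by code.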